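## The problem

The target 26 is a trans-fused bicyclo[5.3.0]decane: a cycloheptanone (ring atoms C2, C3, C4, C5, C6, C10, C11; carbonyl at C10) shares the C5–C6 bond with a cyclopentane (C5, C6, C7, C8, C9), and quaternary C11 carries a two-carbon chain ending at C4 of a furan-2(5H)-one. There are five stereocentres: C2 (CHMe), C11 (quaternary), C5 (tertiary alcohol at the fusion), C6 (fusion hydrogen) and C8 (secondary alcohol). The C2 and C11 methyl groups and both hydroxyls lie on one face, the C11 chain and the C6 hydrogen on the other. C2 and C11 are neighbours and can be set together, but C5 is 1,4 to both across a flexible seven-membered ring, so a free reagent cannot be trusted to find the right face of C5. The C11 chain, however, sits on exactly the face that the C9 substituent of C5 must occupy and can deliver it; C5 can then control C6, and C5 and C6 together differentiate the faces of C8. The sensitive parts are the aldol-type unit C5(OH)–C6(H)–C10(=O) (dehydration, retro-aldol cleavage, epimerisation of the fusion hydrogen) and the butenolide (bases, hydrides, metal hydrides), so C10 is masked early and freed last and the butenolide is attached late. The feature that invites the key step is the cyclopentane C5–C6–C7–C8–C9 with oxygen on C8 and hydrogen on C6: opened at C7–C8 it is a 4-pentenal (C8 aldehyde, C9, C5, exocyclic C6=C7 methylene) whose C9 is quaternary and whose alkene, between fully substituted C5 and C10, has no allylic hydrogen.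

## Retrosynthesis

**26 ⇒ 25 ⇒ 24 (no skeletal bond cut).** In 25, C10 is a dioxolane and the C5 hydroxyl a triethylsilyl ether, so the fragile β-hydroxy ketone exists only after the last step. Masking C10 as an alcohol instead would mean telling two secondary alcohols (C8, C10) apart at the end. 25 comes from ketone 24 by hydride addition to C8, which must occur from the face of the C6 hydrogen and spare the butenolide.

**24 ⇒ 21 + 22 (chain CH2–butenolide C4 bond).** A late C(sp3)–C(sp2) coupling with commercial 22 is preferred to building the butenolide on the chain or carrying its alkene through a rhodium hydride step. Iodide 21 lacks four carbons and the only base-sensitive unit; it follows from silyl ether 19 through alcohol 20. The coupling must tolerate the C8 ketone.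

**19 ⇒ 18 (C7–C8, with H returned from C6).** Cutting C5–C6 instead (aldol) would demand a ten-membered diketone and leave the fusion to chance. Cutting C7–C8 gives aldehyde 18 with an exocyclic methylene: one ring and one stereocentre (C6) fewer. The forward step must join C8 to C7 and put hydrogen on C6 from the face of the arm.

**18 ⇒ 17 ⇒ 16 (C8–O bond restored).** The C8 aldehyde and the chain alcohol of diol 17 are the two halves of a reduced ester. Joining them gives lactone 16, in which the C5 substituent and the C11 chain, which must be cis, form one bridge. The forward step is a partial lactone reduction followed by silylation.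

**16 ⇒ 14 (C5–C9).** An intermolecular enolate addition to a C5 ketone would depend on 1,4-induction from C2 and C11. The intramolecular Reformatsky reaction of bromo ester 14 can reach only one face. 14 is monocyclic and lacks the C5 stereocentre. The forward step is a 1,2-addition to an α-methylene ketone that closes a bridged nine-membered lactone.

**14 ⇒ 12 ⇒ 10 + 11 (C5–O bond with allylic transposition; ester C–O).** Enolate methylenation of a C5 ketone is avoided: it could enolise towards C4 as well as C6, and a C6 enolate β to the ketal can expel alkoxide. Instead the enone comes from trisubstituted alkene 12 (C5=C6, methyl C7) by an ene reaction that places oxygen on C5 and moves the alkene to C6=C7. 12 is the ester of alcohol 10 with acid bromide 11.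

**10 ⇒ 9 ⇒ 8 ⇒ 7 ⇒ 5 ⇒ 4 (C6–C7; then C6 removed).** The methyl C7 is attached to vinyl bromide 8 by cross-coupling to give 9, and the ester of 9 is reduced to 10. Bromo enone 7 is the product of a one-carbon ring expansion of cyclohexanone 4 through its enol ether 5. Because C11 is quaternary only one enol ether can form, and the expansion delivers the C6 halide and the C5=C6 unsaturation in one operation.

**4 ⇒ 1 + 2 + a methyl nucleophile (C2–CH3 and C11–CH2).** Both stereocentres arise from achiral commercial 1 in one operation. The ring constraint makes the trans alkylation of the enolate dependable, which an acyclic construction of a quaternary/tertiary pair would not offer.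

## Roads not taken

**Alternative 1:** The skeleton is traced to the halimane-type octalin A2 (C5=C10 alkene), made by cationic cyclisation of the open-chain epoxy triene A1.
- Key step: FSO3H or MeAlCl2 opens the epoxide, two cation–olefin closures form C9–C5 and C10–C11, a hydride moves from C11 to C2, a methyl from C10 to C11, and loss of the C5 proton gives A2. A2 would still need ozonolysis of C5=C10 and a transannular aldol closure of C5–C6 to reach 26.
- Merits: both carbocycles, C2, C11 and C8 come from one epoxide stereocentre in a single step; the route would be well under ten steps and nearly free of protecting groups.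
- Weak points: the cascade must stop after exactly one hydride and one methyl shift and lose one particular proton, while unshifted (labdane-type) and further-shifted (clerodane-type) products compete. The later aldol in a ten-membered ring must give the trans C5/C6 relation without any control element.
- Comparison: on step count this road is clearly better, and if the cascade were selective it would be the route of choice. The chosen plan sets against it that each stereocentre, and the fusion in particular, is fixed by a separate, intramolecularly enforced event.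

**Alternative 2:** The cut is C4–C5 of the seven-membered ring.
- Key step: 9-BBN adds to the C2 vinyl group of triflate A3, and PdCl2(dppf)/Cs2CO3 couples the C4 borane with the C5 enol triflate (B-alkyl Suzuki–Miyaura) to give enone A4.
- Merits: convergent, with C8 present from the start; the ring closure is of a dependable type and needs no medium-ring tether.
- Weak points: A4 has a tetrasubstituted C5=C6 enone. Turning it into the C5 alcohol with a trans C6 hydrogen is a net anti hydration of a hindered enone under late substrate control, and the acyclic C2/C11 pair and the acyl cyclopentenyl triflate add steps.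
- Comparison: its ring closure is more certain than the tethered Reformatsky step of the chosen plan, and convergence is a real advantage. The chosen plan answers with two intramolecular relays (C11 to C5, C5 to C6) for the very stereocentres this road leaves open.

**Alternative 3:** The cuts are C6–C10 and C5–C6.
- Key step: SnCl4 activates the C10 ketone of cyclohexanone A5, the tethered diazo ester carbon C6 adds, and C5 migrates from C10 to C6 as N2 leaves, giving β-keto ester A6 with both rings.
- Merits: one step makes both rings; C5 migrates with retention and C8 is preset.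
- Weak points: C11 can migrate instead of the oxygen-bearing C5, the Lewis acid threatens the tertiary silyl ether, and the C6 hydrogen arises only on dealkoxycarbonylation by protonation of an enol. A5 itself needs C5 set relative to C11 without a relay.
- Comparison: it is superior in ring-forming economy. The chosen plan forms one bond per ring-building step but with a defined regio- and stereochemical outcome each time.

Key step: step 12

Remark: locants C2–C11 are those of the target skeleton, and descriptors such as (2R,11S) in descriptive names refer to them; the sense of induction in step 1 is assumed to be selectable through the ligand enantiomer.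

## Route

Step 1
Reactants: 1 2-methylcyclohex-2-en-1-one; 2 ethyl bromoacetate
Product: 4 ethyl 2-[(1S,2R)-1,2-dimethyl-6-oxocyclohexyl]acetate, via bromomagnesium enolate 3 (not isolated)
Conditions: MeMgBr, Cu(OTf)2 (3 mol %), chiral hydroxyalkyl imidazolinium salt (carbene precursor, 4 mol %), Et2O, −30 °C; then 2, DMPU, −30 → 20 °C
Reagents that add atoms: methylmagnesium bromide, C[Mg]Br
Why: Copper-catalysed asymmetric conjugate addition of a Grignard reagent to an α-substituted cyclohexenone with enolate alkylation; the ligand fixes C2 (R), and enolate 3, whose C2 methyl sits pseudoaxial to avoid allylic 1,2-strain, is alkylated on the opposite face, so the acetate arm ends trans to the C2 methyl (11S).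

Step 2
Reactants: 4 keto ester
Product: 5 ethyl 2-[(1S,6R)-1,6-dimethyl-2-(trimethylsilyloxy)cyclohex-2-en-1-yl]acetate
Conditions: TMSOTf, Et3N, CH2Cl2, 0 °C
Reagents that add atoms: trimethylsilyl trifluoromethanesulfonate, C[Si](C)(C)OS(=O)(=O)C(F)(F)F
Why: Soft enolisation; C11 is quaternary, so the ketone can enolise only towards C5 and one enol ether forms, while the less acidic ester is left alone.

Step 3
Reactants: 5 silyl enol ether
Product: 7 ethyl 2-[(1S,2R)-6-bromo-1,2-dimethyl-7-oxocyclohept-5-en-1-yl]acetate, via dibromocyclopropane 6 (not isolated)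
Conditions: CHBr3, KOt-Bu, pentane, −20 → 20 °C; then toluene, 80 °C
Reagents that add atoms: bromoform, BrC(Br)Br
Why: Dibromocarbene cyclopropanation of the enol ether and thermal ring opening with loss of bromide and the silyl group (one-carbon ring expansion to a 2-bromocycloalk-2-enone); the carbene carbon becomes C6 between C10 and C5 and no stereocentre is touched.

Step 4
Reactants: 7 bromo enone
Product: 8 ethyl 2-[(6S,7R)-11-bromo-6,7-dimethyl-1,4-dioxaspiro[4.6]undec-10-en-6-yl]acetate
Conditions: 1,2-bis(trimethylsilyloxy)ethane, TMSOTf (5 mol %), CH2Cl2, −78 → 0 °C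
Reagents that add atoms: 1,2-bis(trimethylsilyloxy)ethane, C[Si](C)(C)OCCO[Si](C)(C)C
Why: Aprotic silyl-transfer ketalisation, the method suited to enones and hindered ketones; the vinyl bromide keeps the alkene in place and the ester cannot transesterify.

Step 5
Reactants: 8 bromo ketal
Product: 9 ethyl 2-[(6S,7R)-6,7,11-trimethyl-1,4-dioxaspiro[4.6]undec-10-en-6-yl]acetate
Conditions: MeZnCl, Pd(P(t-Bu)3)2 (3 mol %), THF, 50 °C
Reagents that add atoms: methylzinc chloride, C[Zn]Cl
Why: Negishi coupling of an alkenyl bromide, tolerant of ester and ketal; the bulky electron-rich phosphine copes with the bromide beside the spiro carbon, and the methyl introduced is C7.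

Step 6
Reactants: 9 ester
Product: 10 2-[(6S,7R)-6,7,11-trimethyl-1,4-dioxaspiro[4.6]undec-10-en-6-yl]ethan-1-ol
Conditions: LiAlH4, THF, 0 °C
Reagents that add atoms: none
Why: Hydride reduction of the ester to the primary alcohol of the C11 chain; ketal and trisubstituted alkene are inert.

Step 7
Reactants: 10 alcohol; 11 2-bromo-2-methylpropanoyl bromide
Product: 12 2-[(6S,7R)-6,7,11-trimethyl-1,4-dioxaspiro[4.6]undec-10-en-6-yl]ethyl 2-bromo-2-methylpropanoate
Conditions: pyridine, DMAP (cat.), CH2Cl2, 0 °C
Reagents that add atoms: none
Why: Acylation of a primary alcohol by an acid bromide; it places C8, C9 and the gem-dimethyl group on the C11 chain, on the ring face that the C5 substituent must later occupy.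

Step 8
Reactants: 12 bromo ester
Product: 14 2-[(6S,7R)-6,7-dimethyl-11-methylidene-10-oxo-1,4-dioxaspiro[4.6]undecan-6-yl]ethyl 2-bromo-2-methylpropanoate, via allylic hydroperoxide 13 (not isolated)
Conditions: O2, visible light, tetraphenylporphyrin (cat.), CH2Cl2, 0 °C; then Ac2O, pyridine, DMAP (cat.), 0 → 20 °C
Reagents that add atoms: oxygen, O=O
Why: Schenck ene reaction of singlet oxygen, then Kornblum–DeLaMare dehydration of the secondary hydroperoxide; with the bulky spiro carbon geminal to the C7 methyl, oxygen should bond to the less hindered C5 and a C7 hydrogen be removed (geminal selectivity), giving the exocyclic alkene, and C5 is then oxidised to the ketone.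

Step 9
Reactants: 14 enone bromo ester
Product: 16 bridged hydroxy lactone (2R,5S,11S), via samarium enolate 15 (not isolated)
Conditions: SmI2 (2.5 equiv), THF, −78 °C, slow addition of 14 (final 0.005 M); then pH 7 buffer
Reagents that add atoms: none
Why: Samarium diiodide-mediated intramolecular Reformatsky reaction, known for medium and large lactones: the α-bromo ester is reduced far faster than the enone and the trivalent samarium enolate adds 1,2 to the chelated C5 ketone. C5 is set by C11, because the five-atom tether can reach the carbonyl only from the face bearing the C11 chain, so C9 ends cis to the chain and the hydroxyl cis to the C11 methyl.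

Step 10
Reactants: 16 bridged hydroxy lactone
Product: 17 hydroxy aldehyde diol (2R,5R,11S)
Conditions: i-Bu2AlH (3.2 equiv), CH2Cl2, −78 °C; aq. potassium sodium tartrate
Reagents that add atoms: none
Why: Partial reduction of a lactone: the aluminium hemiacetal persists at −78 °C, and since a nine-membered lactol is not favoured the open hydroxy aldehyde results, freeing the C8 aldehyde and the chain alcohol together.

Step 11
Reactants: 17 hydroxy aldehyde diol
Product: 18 bis(triethylsilyl) ether aldehyde (2R,5R,11S)
Conditions: TESOTf (2.5 equiv), 2,6-lutidine, CH2Cl2, −78 → 0 °C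
Reagents that add atoms: triethylsilyl trifluoromethanesulfonate, CC[Si](CC)(CC)OS(=O)(=O)C(F)(F)F
Why: Silyl triflate silylation, reactive enough for the tertiary allylic hydroxyl; the aldehyde has no α-hydrogen and cannot enolise.

Step 12
Reactants: 18 bis(triethylsilyl) ether aldehyde
Product: 19 trans-fused cyclopentanone (2R,5S,6S,11S)
Conditions: [Rh(dppe)]ClO4 (10 mol %; from [Rh(nbd)(dppe)]ClO4 and H2), CH2Cl2, 25 °C
Reagents that add atoms: none
Why: Intramolecular alkene hydroacylation of a 4-pentenal, the reaction type established for cationic monovalent rhodium bisphosphine catalysts of this class. Oxidative addition of the C8–H bond gives an acyl hydride of trivalent rhodium, held by the C9–C5 link over the face of the C6=C7 methylene on which the arm sits. Syn insertion places hydride on C6 and rhodium on the unhindered C7, and C–C reductive elimination from the six-membered acyl(alkyl)rhodacycle forms C7–C8. The cyclopentanone thus closes through a metallacycle and not by direct attack of C8 on C7, which would be a 5-endo-trig closure out of reach of acyl anion or acyl radical equivalents. The only new stereocentre, C6, is set by C5: hydrogen arrives on the face of C9, trans to the C5 oxygen, giving the trans fusion. Cyclisation must beat decarbonylation; the chelating dppe, the Thorpe–Ingold effect of the substituents on C9 and C5, and the absence of an α-hydrogen on C9 favour it. Regiochemistry is fixed because the other insertion would lead to a cyclobutanone, and the methylene, lacking allylic hydrogens at C5 and C10, cannot be isomerised by the rhodium hydride.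

Step 13
Reactants: 19 trans-fused cyclopentanone
Product: 20 primary alcohol (2R,5S,6S,11S)
Conditions: AcOH/THF/H2O (3:1:1), 0 → 20 °C
Reagents that add atoms: none
Why: Acid solvolysis distinguishes silyl ethers by steric access: the primary triethylsilyl ether is cleaved, the tertiary one at C5 and the hindered dioxolane are not.

Step 14
Reactants: 20 primary alcohol
Product: 21 primary iodide (2R,5S,6S,11S)
Conditions: I2, PPh3, imidazole, CH2Cl2, 0 °C
Reagents that add atoms: iodine, II
Why: Appel-type iodination of a primary alcohol under buffered conditions; ketone, ketal and tertiary silyl ether do not react.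

Step 15
Reactants: 21 primary iodide; 22 4-bromofuran-2(5H)-one
Product: 24 butenolide ketone (2R,5S,6S,11S), via alkylzinc iodide 23 (not isolated)
Conditions: Zn dust, LiCl, THF, 40 °C; then 22, Pd(OAc)2 (5 mol %), SPhos (10 mol %), THF, 25 °C
Reagents that add atoms: none
Why: Zinc insertion into the primary iodide and Negishi coupling with the β-bromo butenolide; organozinc halides leave the C8 ketone alone and the neutral conditions spare the butenolide.

Step 16
Reactants: 24 butenolide ketone
Product: 25 C8 alcohol (2R,5S,6S,8R,11S)
Conditions: NaBH4, CeCl3·7H2O, MeOH/THF, −78 °C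
Reagents that add atoms: none
Why: Luche reduction: the cyclopentanone is reduced at −78 °C without touching the unsaturated lactone. One face of C8 is screened by the C5 silyl ether and the C10 ketal carbon (both 1,3 to C8 on the trans-fused ring), so hydride enters from the face of the C6 hydrogen and the hydroxyl ends cis to the C5 oxygen.

Step 17
Reactants: 25 C8 alcohol
Product: 26 (2R,3aS,5S,6R,8aS)-2,8a-dihydroxy-1,1,5,6-tetramethyl-5-[2-(5-oxo-2,5-dihydrofuran-3-yl)ethyl]octahydroazulen-4(1H)-one
Conditions: 1 M aq. HCl, THF, 0 → 20 °C
Reagents that add atoms: water, O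
Why: Acid hydrolysis removes the dioxolane and the tertiary silyl ether together; it is kept cold and dilute because the product is a β-hydroxy ketone with an enolisable fusion hydrogen, and no stereocentre is formed.

## Compound list

1 | 2-methylcyclohex-2-en-1-one | CC1=CCCCC1=O | starting material
2 | ethyl bromoacetate | CCOC(=O)CBr | starting material
3 | bromomagnesium (3R)-2,3-dimethylcyclohex-1-en-1-olate | C[C@@H]1CCCC(O[Mg]Br)=C1C | intermediate
4 | ethyl 2-[(1S,2R)-1,2-dimethyl-6-oxocyclohexyl]acetate | C[C@@H]1CCCC(=O)[C@@]1(C)CC(=O)OCC | intermediate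
5 | ethyl 2-[(1S,6R)-1,6-dimethyl-2-(trimethylsilyloxy)cyclohex-2-en-1-yl]acetate | C[C@@H]1CCC=C(O[Si](C)(C)C)[C@@]1(C)CC(=O)OCC | intermediate
6 | ethyl 2-[(2S,3R)-7,7-dibromo-2,3-dimethyl-1-(trimethylsilyloxy)bicyclo[4.1.0]heptan-2-yl]acetate (mixture at the cyclopropane carbons) | C[C@@H]1CCC2C(Br)(Br)C2(O[Si](C)(C)C)[C@@]1(C)CC(=O)OCC | intermediate
7 | ethyl 2-[(1S,2R)-6-bromo-1,2-dimethyl-7-oxocyclohept-5-en-1-yl]acetate | C[C@@H]1CCC=C(Br)C(=O)[C@@]1(C)CC(=O)OCC | intermediate
8 | ethyl 2-[(6S,7R)-11-bromo-6,7-dimethyl-1,4-dioxaspiro[4.6]undec-10-en-6-yl]acetate | C[C@@H]1CCC=C(Br)C2(OCCO2)[C@@]1(C)CC(=O)OCC | intermediate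
9 | ethyl 2-[(6S,7R)-6,7,11-trimethyl-1,4-dioxaspiro[4.6]undec-10-en-6-yl]acetate | C[C@@H]1CCC=C(C)C2(OCCO2)[C@@]1(C)CC(=O)OCC | intermediate
10 | 2-[(6S,7R)-6,7,11-trimethyl-1,4-dioxaspiro[4.6]undec-10-en-6-yl]ethan-1-ol | C[C@@H]1CCC=C(C)C2(OCCO2)[C@@]1(C)CCO | intermediate
11 | 2-bromo-2-methylpropanoyl bromide | CC(C)(Br)C(=O)Br | starting material
12 | 2-[(6S,7R)-6,7,11-trimethyl-1,4-dioxaspiro[4.6]undec-10-en-6-yl]ethyl 2-bromo-2-methylpropanoate | C[C@@H]1CCC=C(C)C2(OCCO2)[C@@]1(C)CCOC(=O)C(C)(C)Br | intermediate
13 | C5 hydroperoxide of the C6-methylidene ketal (C5 epimers), bromoisobutyrate on the C11 chain; (2R,11S) | C[C@@H]1CCC(OO)C(=C)C2(OCCO2)[C@@]1(C)CCOC(=O)C(C)(C)Br | intermediate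
14 | 2-[(6S,7R)-6,7-dimethyl-11-methylidene-10-oxo-1,4-dioxaspiro[4.6]undecan-6-yl]ethyl 2-bromo-2-methylpropanoate | C[C@@H]1CCC(=O)C(=C)C2(OCCO2)[C@@]1(C)CCOC(=O)C(C)(C)Br | intermediate
15 | diiodosamarium enolate (ketene acetal) of the isobutyrate ester of the C11 chain in 14 | C[C@@H]1CCC(=O)C(=C)C2(OCCO2)[C@@]1(C)CCOC(O[Sm](I)I)=C(C)C | intermediate
16 | bridged hydroxy lactone: cycloheptane with C5–OH, C6 methylidene and C10 ethylene ketal, C5 and C11 joined by the bridge C5–C(CH3)2–C(=O)–O–CH2–CH2–C11; (2R,5S,11S) | C[C@@H]1CC[C@]2(O)C(=C)C3(OCCO3)[C@@]1(C)CCOC(=O)C2(C)C | intermediate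
17 | 2-methylpropanal bearing at its C2 the ring carbon C5 (C5–OH, C6 methylidene, C10 ethylene ketal, C11 methyl and 2-hydroxyethyl, C2 methyl); (2R,5R,11S) | C[C@@H]1CC[C@@](O)(C(C)(C)C=O)C(=C)C2(OCCO2)[C@@]1(C)CCO | intermediate
18 | bis(triethylsilyl) ether of 17 (C5–OSiEt3 and CH2CH2OSiEt3); (2R,5R,11S) | C[C@@H]1CC[C@@](O[Si](CC)(CC)CC)(C(C)(C)C=O)C(=C)C2(OCCO2)[C@@]1(C)CCO[Si](CC)(CC)CC | intermediate
19 | trans-fused bicyclo[5.3.0]decane: C8 ketone, C9 gem-dimethyl, C5–OSiEt3, C6–H trans to it, C10 ethylene ketal, C11 methyl and CH2CH2OSiEt3, C2 methyl; (2R,5S,6S,11S) | C[C@@H]1CC[C@]2(O[Si](CC)(CC)CC)[C@H](CC(=O)C2(C)C)C3(OCCO3)[C@@]1(C)CCO[Si](CC)(CC)CC | intermediate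
20 | primary alcohol from 19 (C11–CH2CH2OH) | C[C@@H]1CC[C@]2(O[Si](CC)(CC)CC)[C@H](CC(=O)C2(C)C)C3(OCCO3)[C@@]1(C)CCO | intermediate
21 | primary iodide from 20 (C11–CH2CH2I) | C[C@@H]1CC[C@]2(O[Si](CC)(CC)CC)[C@H](CC(=O)C2(C)C)C3(OCCO3)[C@@]1(C)CCI | intermediate
22 | 4-bromofuran-2(5H)-one | BrC1=CC(=O)OC1 | starting material
23 | alkylzinc iodide from 21 (C11–CH2CH2ZnI) | C[C@@H]1CC[C@]2(O[Si](CC)(CC)CC)[C@H](CC(=O)C2(C)C)C3(OCCO3)[C@@]1(C)CC[Zn]I | intermediate
24 | butenolide ketone: as 19 with the chain ending at C4 of furan-2(5H)-one; (2R,5S,6S,11S) | C[C@@H]1CC[C@]2(O[Si](CC)(CC)CC)[C@H](CC(=O)C2(C)C)C3(OCCO3)[C@@]1(C)CCC1=CC(=O)OC1 | intermediate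
25 | C8 alcohol from 24, hydroxyl cis to the C5 oxygen; (2R,5S,6S,8R,11S) | C[C@@H]1CC[C@]2(O[Si](CC)(CC)CC)[C@H](C[C@@H](O)C2(C)C)C3(OCCO3)[C@@]1(C)CCC1=CC(=O)OC1 | intermediate
26 | (2R,3aS,5S,6R,8aS)-2,8a-dihydroxy-1,1,5,6-tetramethyl-5-[2-(5-oxo-2,5-dihydrofuran-3-yl)ethyl]octahydroazulen-4(1H)-one (CNP0077405.1) | C[C@@H]1CC[C@]2(O)[C@H](C[C@@H](O)C2(C)C)C(=O)[C@@]1(C)CCC1=CC(=O)OC1 | target

## Step count and least certain steps

Total: 17 steps. Longest linear sequence: 17 steps (1 to 26).

**Step 12 (key step).** Decarbonylation of the acyl rhodium hydride may outrun hydride insertion, because the methylene lies between two fully substituted carbons (silylated C5, ketal C10) and is slow to coordinate; the catalyst would then die as a rhodium carbonyl.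
- Fallback (from 17, returning at 26): run the same closure on the less crowded, conjugated C10 ketone, a 4-acyl-4-pentenal of the kind these catalysts are known to cyclise.
- Hydrolysis of the dioxolane of 17 (PPTS, aqueous acetone, 40 °C) would give enone diol aldehyde F1, and bis-silylation (TESOTf, 2,6-lutidine) aldehyde F2.
- Hydroacylation would give diketone F3, which is taken through the operations of steps 13 to 16: primary alcohol F4, iodide F5, alkylzinc iodide F6, butenolide F7 and C8 alcohol F8. The C10 ketone, flanked by C11 and C6, is expected to resist NaBH4/CeCl3 at −78 °C.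
- Desilylation of F8 with HF·pyridine gives 26.

**Step 9.** Closure of the bridged nine-membered ring may be slow, so that the samarium enolate is protonated, adds in conjugate fashion to C7, or the enone is reduced by excess SmI2.
- Fallback (from 10, returning at 18): intermolecular addition with separation of epimers.
- Silylation (TESCl, imidazole) gives silyl ether F9; photo-oxygenation to hydroperoxide F10 and dehydration as in step 8 give enone F11.
- The lithium enolate of ethyl 2-methylpropanoate with CeCl3 at −78 °C gives hydroxy ester F12 after chromatographic removal of its C5 epimer (no facial guarantee here).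
- Silylation (TESOTf) gives F13, and i-Bu2AlH reduction of its ester gives 18.

**Step 8.** Site selectivity of the ene reaction may be poor: oxygen bonding at C6 with abstraction of a C4 hydrogen gives a tertiary hydroperoxide that cannot be dehydrated to 14.
- Fallback (from 12, returning at 14): stepwise transposition. Epoxidation with mCPBA gives epoxide F14; diethylaluminium 2,2,6,6-tetramethylpiperidide removes a C7 hydrogen and opens it to the exo-methylene allylic alcohol F15; Dess–Martin periodinane oxidises F15 to 14.

**Step 4.** Ketalisation may stall, because C10 is next to quaternary C11 and its carbonyl is deactivated by the α-bromine.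
- Fallback (from 7, returning at 9): invert the order. Negishi methylation of 7 first gives the more basic methyl enone F16, which is then ketalised with the same bis-silyl glycol reagent to 9, bypassing 8.

## Further compounds

F1 | step 12 | enone diol aldehyde (C10 ketone, C5–OH, chain OH) | C[C@@H]1CC[C@@](O)(C(C)(C)C=O)C(=C)C(=O)[C@@]1(C)CCO
F2 | step 12 | bis(triethylsilyl) ether of F1 | C[C@@H]1CC[C@@](O[Si](CC)(CC)CC)(C(C)(C)C=O)C(=C)C(=O)[C@@]1(C)CCO[Si](CC)(CC)CC
F3 | step 12 | trans-fused C8,C10-diketone bis(triethylsilyl) ether | C[C@@H]1CC[C@]2(O[Si](CC)(CC)CC)[C@H](CC(=O)C2(C)C)C(=O)[C@@]1(C)CCO[Si](CC)(CC)CC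
F4 | step 12 | primary alcohol of the diketone series | C[C@@H]1CC[C@]2(O[Si](CC)(CC)CC)[C@H](CC(=O)C2(C)C)C(=O)[C@@]1(C)CCO
F5 | step 12 | primary iodide of the diketone series | C[C@@H]1CC[C@]2(O[Si](CC)(CC)CC)[C@H](CC(=O)C2(C)C)C(=O)[C@@]1(C)CCI
F6 | step 12 | alkylzinc iodide of the diketone series | C[C@@H]1CC[C@]2(O[Si](CC)(CC)CC)[C@H](CC(=O)C2(C)C)C(=O)[C@@]1(C)CC[Zn]I
F7 | step 12 | butenolide diketone | C[C@@H]1CC[C@]2(O[Si](CC)(CC)CC)[C@H](CC(=O)C2(C)C)C(=O)[C@@]1(C)CCC1=CC(=O)OC1
F8 | step 12 | C8 alcohol, C10 ketone, C5 silyl ether | C[C@@H]1CC[C@]2(O[Si](CC)(CC)CC)[C@H](C[C@@H](O)C2(C)C)C(=O)[C@@]1(C)CCC1=CC(=O)OC1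
F9 | step 9 | triethylsilyl ether of 10 | C[C@@H]1CCC=C(C)C2(OCCO2)[C@@]1(C)CCO[Si](CC)(CC)CC
F10 | step 9 | C5 hydroperoxide with C6 methylidene, chain silyl ether | C[C@@H]1CCC(OO)C(=C)C2(OCCO2)[C@@]1(C)CCO[Si](CC)(CC)CC
F11 | step 9 | C5 ketone with C6 methylidene, chain silyl ether | C[C@@H]1CCC(=O)C(=C)C2(OCCO2)[C@@]1(C)CCO[Si](CC)(CC)CC
F12 | step 9 | C5 hydroxy ethyl ester (wanted C5 epimer) | C[C@@H]1CC[C@@](O)(C(C)(C)C(=O)OCC)C(=C)C2(OCCO2)[C@@]1(C)CCO[Si](CC)(CC)CC
F13 | step 9 | C5 triethylsilyl ether of F12 | C[C@@H]1CC[C@@](O[Si](CC)(CC)CC)(C(C)(C)C(=O)OCC)C(=C)C2(OCCO2)[C@@]1(C)CCO[Si](CC)(CC)CC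
F14 | step 8 | C5–C6 epoxide of 12 | C[C@@H]1CCC2OC2(C)C3(OCCO3)[C@@]1(C)CCOC(=O)C(C)(C)Br
F15 | step 8 | C5 allylic alcohol with C6 methylidene | C[C@@H]1CCC(O)C(=C)C2(OCCO2)[C@@]1(C)CCOC(=O)C(C)(C)Br
F16 | step 4 | ethyl 2-[(1S,2R)-1,2,6-trimethyl-7-oxocyclohept-5-en-1-yl]acetate | C[C@@H]1CCC=C(C)C(=O)[C@@]1(C)CC(=O)OCC
A1 | alternative 1 | open-chain (E,E)-epoxy triene butenolide | CC1(C)O[C@@H]1CC/C(C)=C/CC/C(C)=C/CCC1=CC(=O)OC1
A2 | alternative 1 | halim-5(10)-ene-type octalin alcohol | C[C@@H]1CCC2=C(CC[C@@H](O)C2(C)C)[C@@]1(C)CCC1=CC(=O)OC1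
A3 | alternative 2 | C2-vinyl ketone with cyclopentenyl C5 enol triflate | C=C[C@@H](C)[C@](C)(CCOCc1ccc(OC)cc1)C(=O)C1=C(OS(=O)(=O)C(F)(F)F)C(C)(C)[C@H](O[Si](C)(C)C(C)(C)C)C1
A4 | alternative 2 | bicyclo[5.3.0]decenone with C5=C6 conjugated to C10 | C[C@@H]1CCC2=C(C[C@@H](O[Si](C)(C)C(C)(C)C)C2(C)C)C(=O)[C@@]1(C)CCOCc1ccc(OC)cc1
A5 | alternative 3 | cyclohexanone with tethered α-diazo ester | C[C@@H]1CC[C@@](O[Si](C)(C)C)(C(C)(C)[C@H](O[Si](C)(C)C(C)(C)C)CC(=[N+]=[N-])C(=O)OCC)C(=O)[C@@]1(C)CCO[Si](C)(C)C(C)(C)C
A6 | alternative 3 | bicyclo[5.3.0]decanone β-keto ester (ester on C6) | C[C@@H]1CC[C@]2(O[Si](C)(C)C)[C@@](C[C@@H](O[Si](C)(C)C(C)(C)C)C2(C)C)(C(=O)OCC)C(=O)[C@@]1(C)CCO[Si](C)(C)C(C)(C)C
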